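Slowness was what I measured first. Target crept on in both runs long after the substrate had dropped.

| flask | substrate | coupling partner | remark | time |
|---|---|---|---|---|
| noon | 0.25 M | 0.225 M (fed, over 5.0 h) | the very flask that is asked about, followed so far |  |
| dawn | 0.17 M | 0.225 M (fed, over 5.0 h) | run made earlier |  |
| flask | 0.25 M | 0.225 M (fed, over 5.0 h) |  | 40 h |

| run | time / h | substrate / % | target / % |
|---|---|---|---|
| noon | 1.33 | 21.2 | 1.0 |
| noon | 2.00 | 17.6 | 0 |
| noon | 4.00 | 15.2 | 1.0 |
| noon | 6.00 | 14.2 | 1.9 |
| noon | 10.0 | 14.2 | 4.8 |
| noon | 15.0 | 12.9 | 7.0 |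
| dawn | 3.00 | 15.2 | 1.0 |
| dawn | 5.00 | 14.7 | 2.0 |
| dawn | 8.00 | 13.3 | 2.8 |
| dawn | 15.0 | 12.9 | 7.6 |
| dawn | 25.0 | 11.5 | 12.3 |
| dawn | 40.0 | 9.9 | 19.4 |

(readings scatter by 0.5 percentage points)

1. the state of affairs at 40 h: stopped, and by what, or still going (it is still moving / all of the substrate has reacted / the coupling partner has run out first / forward and back rates have come level)
2. conversion of substrate at 40 h
3. amount of target at 40 h, in percent of the substrate charged

- the reaction counts as stopped when no species that holds the substrate changes by six tenths of a point or more over the second half of the time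

I worked with the fraction not yet target, not with the target made. In the dawn run it fell from 92.4% at 15.0 h to 80.6% at 40.0 h, a clock of 0.00547 h⁻¹. That made 127 h the pseudo-first-order half-life of the fraction not yet target. The noon flask read 7.0% of target at 15.0 h against 7.6% at dawn, and 12.9% of substrate in both, so I carried the half-life over and took dawn's conversion of 90.1% for noon.

For a lower edge I used noon's own stretch from 10.0 h to 15.0 h, a slower clock of 0.00468 h⁻¹, read through the scatter, and got 17.3%, an estimate and no strict bound. For an upper edge I ran the dawn clock as a straight line from 15.0 h, which lies above that clock's own curve: 19.7%. The half-life itself gave 18.9% at 40 h, with 9.4 percentage points gained after 20.0 h, so I said still moving.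

The forecast said it is still moving, with conversion 90% and target 18.7%, the target inside my bracket, on the ground that the flask “should track dawn, slightly lower”. The flask gave it is still moving, with conversion 88.8% and target 18.1%, the target also inside.

    substrate ⇌ intermediate A (K = 2.67, k = 6.20 × 10⁻⁴ s⁻¹)
    substrate + intermediate C → side product (k = 4.18 × 10⁻⁵ M⁻¹ s⁻¹)
    coupling partner + intermediate B → target (k = 2.69 × 10⁻⁵ M⁻¹ s⁻¹)
    coupling partner + intermediate B ⇌ intermediate C (K = 1.74 M⁻¹, k = 9.69 × 10⁻⁴ M⁻¹ s⁻¹)
    intermediate A ⇌ intermediate D (K = 0.180, k = 1.98 × 10⁻⁴ s⁻¹)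
    intermediate A ⇌ intermediate B (K = 0.860, k = 1.57 × 10⁻⁴ s⁻¹)

In the flask the substrate stood at 14.5% by 5.00 h, with intermediate A at 38.1% and intermediate B at 29.7%. After that, coupling partner and intermediate B went on making target, 9.34% at 20.0 h, with 70% of the partner's charge still there at 40.0 h. From 20.0 h to 40 h the flask's fraction not yet target fell with a half-life of 136 h, beside the carried 127 h. For the neighbour with 0.38 M of coupling partner I divided the carried half-life by the charge ratio, to 75.1 h, which, counted from the start, gave 30.9% of target; that flask held 27.2%.

(The earlier runs and the new flask are simulated for substances that don't exist, noise included.)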